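**Plan**
1. Retrosynthetic cuts, in order: the six O–benzyl bonds; the C2–aryl bond of the flavanone (aryl added to a chromone); O1–C2 and C2–C3 of that chromone ring C (one carbon added to an acetophenone); the C8–C8'' biaryl bond, cut as a ring bond of a seven-membered cyclic silylene bis(aryl ether); the two Si–O bonds; ring C and the C8–I bond of the flavone half, which goes back to phloroacetophenone and 4-(benzyloxy)benzaldehyde.
2. Enabling feature: each carbon of the C8–C8'' bond lies between two oxygens. O7 of flavone ring A and the oxygen that becomes O1 of the flavanone (still a free phenol beside the acetyl group while flavanone ring C is absent) can share one Si(tBu)2 unit, so that C8–I of the flavone faces the only free C–H ortho to that phenol across a seven-membered ring.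
3. Forward ring order: flavone ring C (chalcone, oxidative cyclisation), silylene bridge, biaryl bond with the dioxasilepine ring, bridge opened, chromone ring C of the second half closed through the freed phenol, flavanone by aryl addition, debenzylation.
4. Stereochemistry: C2 (S) is set in the penultimate step by the chiral diphosphine on rhodium, after every basic step; only neutral hydrogenolysis follows.

Key step: step 8

Assumption: the target SMILES defines only C2 and leaves the tetra-ortho-substituted biaryl axis open, so the axis is formed without control and the (2S) product is expected as a mixture of two atropisomers, both of which fit the structure given.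

**Step 1**
Reactants: 1 2,4,6-trihydroxyacetophenone
Product: 2 1-[2,4-bis(benzyloxy)-6-hydroxyphenyl]ethan-1-one
Conditions: BnBr (2.1 equiv), K2CO3, DMF, rt
Reagents that add atoms: benzyl bromide, BrCc1ccccc1
Why: Williamson ether synthesis in which the 4-OH and one of the two equivalent ortho-OH groups are alkylated, while the last OH is hydrogen-bonded to the acetyl carbonyl and should stay free under these mild conditions.

**Step 2**
Reactants: 1 2,4,6-trihydroxyacetophenone
Product: 3 1-[2,6-dihydroxy-4-(methoxymethoxy)phenyl]ethan-1-one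
Conditions: MOMCl (1.0 equiv), K2CO3, acetone, 0 °C to rt
Reagents that add atoms: chloromethyl methyl ether, COCCl
Why: Williamson-type alkylation with a reactive chloromethyl ether, in which the 4-OH (para to the acetyl group, the most acidic and the only one not hydrogen-bonded to the carbonyl) should react first with one equivalent of reagent.

**Step 3**
Reactants: 3 1-[2,6-dihydroxy-4-(methoxymethoxy)phenyl]ethan-1-one
Product: 4 1-[2-(benzyloxy)-6-hydroxy-4-(methoxymethoxy)phenyl]ethan-1-one
Conditions: BnBr (1.05 equiv), K2CO3, acetone, reflux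
Reagents that add atoms: benzyl bromide, BrCc1ccccc1
Why: Williamson ether synthesis on two equivalent OH groups, which should stop at the mono-benzyl stage because the remaining OH is then locked in the hydrogen bond to the carbonyl.

**Step 4**
Reactants: 4 1-[2-(benzyloxy)-6-hydroxy-4-(methoxymethoxy)phenyl]ethan-1-one
Product: 5 1-[6-(benzyloxy)-2-hydroxy-3-iodo-4-(methoxymethoxy)phenyl]ethan-1-one
Conditions: BnMe3N ICl2 (1.05 equiv), NaHCO3, CH2Cl2/MeOH, rt
Reagents that add atoms: benzyltrimethylammonium dichloroiodate, C[N+](C)(C)Cc1ccccc1.Cl[I-]Cl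
Why: Electrophilic aromatic iodination with a mild I+ source, which on hydrogen-bonded 2-hydroxyaryl ketones goes ortho to the free phenol (here C3, between the OH and the MOM ether), while NaHCO3 takes up the HCl and protects the acetal.

**Step 5**
Reactants: 5 1-[6-(benzyloxy)-2-hydroxy-3-iodo-4-(methoxymethoxy)phenyl]ethan-1-one; 6 4-(benzyloxy)benzaldehyde
Product: 7 (2E)-1-[6-(benzyloxy)-2-hydroxy-3-iodo-4-(methoxymethoxy)phenyl]-3-[4-(benzyloxy)phenyl]prop-2-en-1-one
Conditions: KOH (aq), EtOH/THF, rt
Reagents that add atoms: none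
Why: Claisen–Schmidt (crossed aldol) condensation of the methyl ketone with a non-enolisable aldehyde, dehydrating to the conjugated E-enone as the thermodynamic alkene, with aryl iodide, MOM and benzyl ethers inert to hydroxide at room temperature.

**Step 6**
Reactants: 7 (2E)-1-[6-(benzyloxy)-2-hydroxy-3-iodo-4-(methoxymethoxy)phenyl]-3-[4-(benzyloxy)phenyl]prop-2-en-1-one
Product: 9 5-(benzyloxy)-2-[4-(benzyloxy)phenyl]-7-hydroxy-8-iodo-4H-chromen-4-one, via MOM-protected 8-iodoflavone 8 (not isolated)
Conditions: I2 (10 mol %), DMSO, 120 °C; then HCl (3 M in MeOH), THF, 50 °C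
Reagents that add atoms: none
Why: Iodine-catalysed oxidative cyclisation of a 2'-hydroxychalcone in DMSO (oxa-Michael closure through the only free phenol, α-iodination, loss of HI, DMSO reoxidising iodide) should give the flavone with iodine at C8, and methanolic HCl then removes the MOM acetal by acetal exchange without touching the benzyl ethers.

**Step 7**
Reactants: 9 5-(benzyloxy)-2-[4-(benzyloxy)phenyl]-7-hydroxy-8-iodo-4H-chromen-4-one; 2 1-[2,4-bis(benzyloxy)-6-hydroxyphenyl]ethan-1-one
Product: 11 {[5-(benzyloxy)-2-[4-(benzyloxy)phenyl]-8-iodo-4-oxo-4H-chromen-7-yl]oxy}[2-acetyl-3,5-bis(benzyloxy)phenoxy]di-tert-butylsilane, via aryloxysilyl triflate 10 (not isolated)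
Conditions: 9, NaH, THF, 0 °C, then tBu2Si(OTf)2 (1.1 equiv), −78 to 0 °C; then 2 pre-treated with NaH in THF, 0 °C to rt
Reagents that add atoms: di-tert-butylsilyl bis(trifluoromethanesulfonate), CC(C)(C)[Si](OS(=O)(=O)C(F)(F)F)(OS(=O)(=O)C(F)(F)F)C(C)(C)C
Why: Two successive nucleophilic substitutions at silicon (silyl ether formation), in which the first triflate is displaced fast at low temperature and the bulky mono-aryloxy silyl triflate then reacts only with the second, separately added phenoxide to give the unsymmetrical bis(aryloxy)silane.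

**Step 8**
Reactants: 11 {[5-(benzyloxy)-2-[4-(benzyloxy)phenyl]-8-iodo-4-oxo-4H-chromen-7-yl]oxy}[2-acetyl-3,5-bis(benzyloxy)phenoxy]di-tert-butylsilane
Product: 12 silylene-bridged biaryl: 5-(benzyloxy)-2-[4-(benzyloxy)phenyl]-4H-chromen-4-one bonded at C8 to C6 of a 2-acetyl-3,5-bis(benzyloxy)phenoxy ring, with O7 of the chromenone and the phenoxy oxygen both on one Si(tBu)2 (seven-membered dibenzo[d,f][1,3,2]dioxasilepine ring; racemic axis)
Conditions: Pd(OAc)2 (10 mol %), PCy3·HBF4 (20 mol %), CsOPiv (30 mol %), Cs2CO3, 4 Å MS, p-xylene, 130 °C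
Reagents that add atoms: none
Why: Zerovalent palladium, formed from Pd(OAc)2 and PCy3, should insert into the C8–I bond of the flavone; the arylpalladium iodide is held next to the acetophenone ring by the O–Si–O bridge, exchanges iodide for pivalate, cleaves the neighbouring C–H bond by concerted metalation–deprotonation and closes the biaryl bond by reductive elimination. The closest known reaction type is the silicon-tethered palladium-catalysed intramolecular C–H arylation of (2-haloaryloxy)(aryloxy)di-tert-butylsilanes, which after removal of silicon gives unsymmetrical 2,2'-biphenols. The one ring closed is the seven-membered 1,3,2-dioxasilepine, formed by aryl–aryl reductive elimination from an eight-membered diarylpalladacycle. No stereocentre arises; the new tetra-ortho-substituted axis forms without control, in line with the assumption above. The step needs cross-coupling instead of homo-coupling and one defined position on each ring: the iodide marks C8 (not C6) of the flavone, and from the single phenolic oxygen of the acetophenone ring the bridge can reach only the C–H between that oxygen and a benzyloxy group, since the other ortho position carries the acetyl group and the C–H between the two benzyloxy groups would require an impossible para-bridged nine-membered ring. Intermolecular side reactions of the doubly ortho-substituted arylpalladium intermediate (ketone α-arylation, Heck reaction at the flavone C2=C3 bond) should be slow against the tethered C–H cleavage.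

**Step 9**
Reactants: 12 silylene-bridged biaryl
Product: 13 8-[3-acetyl-4,6-bis(benzyloxy)-2-hydroxyphenyl]-5-(benzyloxy)-2-[4-(benzyloxy)phenyl]-7-hydroxy-4H-chromen-4-one
Conditions: HF·pyridine, THF/pyridine, 0 °C to rt
Reagents that add atoms: none
Why: Fluoride-mediated desilylation, in which the strong Si–F bond drives cleavage of both aryl–O–Si bonds of the bridge under mildly acidic conditions that leave benzyl ethers, the flavone and the ketone untouched.

**Step 10**
Reactants: 13 8-[3-acetyl-4,6-bis(benzyloxy)-2-hydroxyphenyl]-5-(benzyloxy)-2-[4-(benzyloxy)phenyl]-7-hydroxy-4H-chromen-4-one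
Product: 14 8-[3-acetyl-4,6-bis(benzyloxy)-2-hydroxyphenyl]-5,7-bis(benzyloxy)-2-[4-(benzyloxy)phenyl]-4H-chromen-4-one
Conditions: BnBr (1.1 equiv), K2CO3, acetone, reflux
Reagents that add atoms: benzyl bromide, BrCc1ccccc1
Why: Williamson ether synthesis selective for the acidic, non-chelated flavone 7-OH, because the other phenol is hydrogen-bonded to the acetyl group and flanked on both sides, as in the selective 7-O-alkylation of 5,7-dihydroxyflavonoids.

**Step 11**
Reactants: 14 8-[3-acetyl-4,6-bis(benzyloxy)-2-hydroxyphenyl]-5,7-bis(benzyloxy)-2-[4-(benzyloxy)phenyl]-4H-chromen-4-one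
Product: 16 5,5',7,7'-tetrakis(benzyloxy)-2-[4-(benzyloxy)phenyl]-4H,4'H-[8,8'-bichromene]-4,4'-dione (racemic axis), via enaminone 15 (not isolated)
Conditions: Me2NCH(OMe)2, toluene, 100 °C; then conc. HCl, CH2Cl2, rt
Reagents that add atoms: N,N-dimethylformamide dimethyl acetal, COC(OC)N(C)C
Why: Chromone synthesis through an enaminone (condensation of the methyl ketone with the formamide acetal, then acid-promoted 6-endo-trig addition of the phenol and loss of dimethylamine), in which the only free phenol is the one ortho to the biaryl bond, so the new pyranone oxygen becomes O1 next to C8.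

**Step 12**
Reactants: 16 5,5',7,7'-tetrakis(benzyloxy)-2-[4-(benzyloxy)phenyl]-4H,4'H-[8,8'-bichromene]-4,4'-dione; 17 4-(benzyloxy)phenylboronic acid
Product: 18 (2S)-5,7-bis(benzyloxy)-8-{5,7-bis(benzyloxy)-2-[4-(benzyloxy)phenyl]-4-oxo-4H-chromen-8-yl}-2-[4-(benzyloxy)phenyl]-2,3-dihydro-4H-chromen-4-one
Conditions: [Rh(OH)(cod)]2 (2.5 mol %), (S)-MeO-F12-BIPHEP (5.5 mol %), toluene, H2O (trace), 50 °C
Reagents that add atoms: none
Why: Rhodium-catalysed asymmetric 1,4-addition of an arylboronic acid (Hayashi–Miyaura reaction) to the 2-unsubstituted chromone, the flavone ring being too hindered at its β-carbon to react; C2 is set by the ligand (S)-2,2'-bis[bis(3,4,5-trifluorophenyl)phosphino]-6,6'-dimethoxy-1,1'-biphenyl, which should deliver the aryl group to the face giving 2S by the facial model that holds for (S)-configured biaryl diphosphines and cyclic enones, and the neutral medium keeps the flavanone from ring-opening.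

**Step 13**
Reactants: 18 (2S)-hexabenzyl ether
Product: 19 (2S)-5,7-dihydroxy-8-[5,7-dihydroxy-2-(4-hydroxyphenyl)-4-oxo-4H-chromen-8-yl]-2-(4-hydroxyphenyl)-2,3-dihydro-4H-chromen-4-one
Conditions: H2 (1 atm), Pd/C (10 wt %), THF/MeOH, rt
Reagents that add atoms: none
Why: Catalytic hydrogenolysis of the six benzyl ethers under neutral conditions, which neither enolises C3 nor opens the pyranone ring, so C2 keeps its configuration, while the flavone C2=C3 bond and the aryl ketones are reduced much more slowly than O-benzyl groups are cleaved.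

**Compound list**
1 | 2,4,6-trihydroxyacetophenone | CC(=O)c1c(O)cc(O)cc1O | starting material
2 | 1-[2,4-bis(benzyloxy)-6-hydroxyphenyl]ethan-1-one | CC(=O)c1c(O)cc(OCc2ccccc2)cc1OCc1ccccc1 | intermediate
3 | 1-[2,6-dihydroxy-4-(methoxymethoxy)phenyl]ethan-1-one | CC(=O)c1c(O)cc(OCOC)cc1O | intermediate
4 | 1-[2-(benzyloxy)-6-hydroxy-4-(methoxymethoxy)phenyl]ethan-1-one | CC(=O)c1c(O)cc(OCOC)cc1OCc1ccccc1 | intermediate
5 | 1-[6-(benzyloxy)-2-hydroxy-3-iodo-4-(methoxymethoxy)phenyl]ethan-1-one | CC(=O)c1c(O)c(I)c(OCOC)cc1OCc1ccccc1 | intermediate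
6 | 4-(benzyloxy)benzaldehyde | O=Cc1ccc(OCc2ccccc2)cc1 | starting material
7 | (2E)-1-[6-(benzyloxy)-2-hydroxy-3-iodo-4-(methoxymethoxy)phenyl]-3-[4-(benzyloxy)phenyl]prop-2-en-1-one | O=C(/C=C/c1ccc(OCc2ccccc2)cc1)c1c(O)c(I)c(OCOC)cc1OCc1ccccc1 | intermediate
8 | 5-(benzyloxy)-2-[4-(benzyloxy)phenyl]-8-iodo-7-(methoxymethoxy)-4H-chromen-4-one | O=c1cc(-c2ccc(OCc3ccccc3)cc2)oc2c(I)c(OCOC)cc(OCc3ccccc3)c12 | intermediate
9 | 5-(benzyloxy)-2-[4-(benzyloxy)phenyl]-7-hydroxy-8-iodo-4H-chromen-4-one | O=c1cc(-c2ccc(OCc3ccccc3)cc2)oc2c(I)c(O)cc(OCc3ccccc3)c12 | intermediate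
10 | {[5-(benzyloxy)-2-[4-(benzyloxy)phenyl]-8-iodo-4-oxo-4H-chromen-7-yl]oxy}di-tert-butylsilyl trifluoromethanesulfonate | O=c1cc(-c2ccc(OCc3ccccc3)cc2)oc2c(I)c(O[Si](OS(=O)(=O)C(F)(F)F)(C(C)(C)C)C(C)(C)C)cc(OCc3ccccc3)c12 | intermediate
11 | {[5-(benzyloxy)-2-[4-(benzyloxy)phenyl]-8-iodo-4-oxo-4H-chromen-7-yl]oxy}[2-acetyl-3,5-bis(benzyloxy)phenoxy]di-tert-butylsilane | O=c1cc(-c2ccc(OCc3ccccc3)cc2)oc2c(I)c(O[Si](Oc3cc(OCc4ccccc4)cc(OCc4ccccc4)c3C(C)=O)(C(C)(C)C)C(C)(C)C)cc(OCc3ccccc3)c12 | intermediate
12 | silylene-bridged biaryl (di-tert-butyl dibenzo[d,f][1,3,2]dioxasilepine joining flavone O7/C8 to the phenoxy oxygen and adjacent carbon of the 2-acetyl-3,5-bis(benzyloxy)phenyl ring; racemic axis) | O=c1cc(-c2ccc(OCc3ccccc3)cc2)oc2c1c(OCc1ccccc1)cc1c2-c2c(OCc3ccccc3)cc(OCc3ccccc3)c(C(C)=O)c2O[Si](C(C)(C)C)(C(C)(C)C)O1 | intermediate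
13 | 8-[3-acetyl-4,6-bis(benzyloxy)-2-hydroxyphenyl]-5-(benzyloxy)-2-[4-(benzyloxy)phenyl]-7-hydroxy-4H-chromen-4-one | O=c1cc(-c2ccc(OCc3ccccc3)cc2)oc2c1c(OCc1ccccc1)cc(O)c2-c1c(OCc2ccccc2)cc(OCc2ccccc2)c(C(C)=O)c1O | intermediate
14 | 8-[3-acetyl-4,6-bis(benzyloxy)-2-hydroxyphenyl]-5,7-bis(benzyloxy)-2-[4-(benzyloxy)phenyl]-4H-chromen-4-one | O=c1cc(-c2ccc(OCc3ccccc3)cc2)oc2c1c(OCc1ccccc1)cc(OCc1ccccc1)c2-c1c(OCc2ccccc2)cc(OCc2ccccc2)c(C(C)=O)c1O | intermediate
15 | 8-{4,6-bis(benzyloxy)-3-[(2E)-3-(dimethylamino)prop-2-enoyl]-2-hydroxyphenyl}-5,7-bis(benzyloxy)-2-[4-(benzyloxy)phenyl]-4H-chromen-4-one | O=c1cc(-c2ccc(OCc3ccccc3)cc2)oc2c1c(OCc1ccccc1)cc(OCc1ccccc1)c2-c1c(OCc2ccccc2)cc(OCc2ccccc2)c(C(=O)/C=C/N(C)C)c1O | intermediate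
16 | 5,5',7,7'-tetrakis(benzyloxy)-2-[4-(benzyloxy)phenyl]-4H,4'H-[8,8'-bichromene]-4,4'-dione (racemic axis) | O=c1cc(-c2ccc(OCc3ccccc3)cc2)oc2c1c(OCc1ccccc1)cc(OCc1ccccc1)c2-c1c(OCc2ccccc2)cc(OCc2ccccc2)c2c(=O)ccoc12 | intermediate
17 | 4-(benzyloxy)phenylboronic acid | OB(O)c1ccc(OCc2ccccc2)cc1 | starting material
18 | (2S)-5,7-bis(benzyloxy)-8-{5,7-bis(benzyloxy)-2-[4-(benzyloxy)phenyl]-4-oxo-4H-chromen-8-yl}-2-[4-(benzyloxy)phenyl]-2,3-dihydro-4H-chromen-4-one | O=C1C[C@@H](c2ccc(OCc3ccccc3)cc2)Oc2c1c(OCc1ccccc1)cc(OCc1ccccc1)c2-c1c(OCc2ccccc2)cc(OCc2ccccc2)c2c(=O)cc(-c3ccc(OCc4ccccc4)cc3)oc12 | intermediate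
19 | (2S)-5,7-dihydroxy-8-[5,7-dihydroxy-2-(4-hydroxyphenyl)-4-oxo-4H-chromen-8-yl]-2-(4-hydroxyphenyl)-2,3-dihydro-4H-chromen-4-one | O=C1C[C@@H](c2ccc(O)cc2)Oc2c1c(O)cc(O)c2-c1c(O)cc(O)c2c(=O)cc(-c3ccc(O)cc3)oc12 | target

**Step count**
Total steps: 13. Longest linear sequence: 12 steps (steps 2 to 13, from 1 to 19); step 1 is a one-step branch that joins at step 7.

**Steps most likely to fail**

Step 8. The C–H cleavage at the crowded position between two oxygens may be slower than proto-deiodination of the arylpalladium intermediate. The Si–O bonds may also be attacked by carbonate or pivalate at the temperature needed. The fallback activates both carbons. It sets out from 9 (through silyl triflate 10) and from 2, and comes back at 12. Compound 2 is iodinated ortho to its free phenol with BnMe3N ICl2 and NaHCO3 as in step 4 to give 1-[4,6-bis(benzyloxy)-2-hydroxy-3-iodophenyl]ethan-1-one F1. Its sodium phenoxide is added to 10 to give {[5-(benzyloxy)-2-[4-(benzyloxy)phenyl]-8-iodo-4-oxo-4H-chromen-7-yl]oxy}[2-acetyl-3,5-bis(benzyloxy)-6-iodophenoxy]di-tert-butylsilane F2. Intramolecular reductive coupling of the two C–I bonds with stoichiometric Ni(cod)2 (zerovalent nickel) and PPh3 in DMF at 50 °C, a nickel-mediated Ullmann-type coupling that tolerates ketones, should then give 12.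

Step 12. Insertion of the electron-rich, hindered chromone into the aryl–rhodium bond may be slow against protodeboronation of 17. Facial selectivity may be poor, or the sense of induction opposite to the model; the sense is to be checked on a simple chromone and the mirror-image ligand used if required. A second aryl group may also add to the ketone of the product. The fallback closes the flavanone ring by oxa-Michael addition and resolves. It sets out from 14 and comes back at 18. Claisen–Schmidt condensation of 14 with 6 (Ba(OH)2·8H2O, MeOH/THF, 40 °C) should give 8-{4,6-bis(benzyloxy)-3-[(2E)-3-[4-(benzyloxy)phenyl]prop-2-enoyl]-2-hydroxyphenyl}-5,7-bis(benzyloxy)-2-[4-(benzyloxy)phenyl]-4H-chromen-4-one F3. Cyclisation with NaOAc in EtOH at reflux gives 18 together with the (2R) isomer of 18 F4. The two are separated by preparative HPLC on a chiral stationary phase, and F4 is returned to the NaOAc conditions, where it re-equilibrates through F3.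

Step 4. Iodination may go to C5 (para to the phenol, between the two ethers) or twice, and the HCl formed may remove the MOM group. The fallback postpones the iodination to the flavone stage. It sets out from 4 and comes back at 9. Claisen–Schmidt condensation of 4 with 6 (KOH, EtOH/THF) gives (2E)-1-[2-(benzyloxy)-6-hydroxy-4-(methoxymethoxy)phenyl]-3-[4-(benzyloxy)phenyl]prop-2-en-1-one F5. I2 (cat.) in DMSO at 120 °C gives 5-(benzyloxy)-2-[4-(benzyloxy)phenyl]-7-(methoxymethoxy)-4H-chromen-4-one F6. Methanolic HCl then gives 5-(benzyloxy)-2-[4-(benzyloxy)phenyl]-7-hydroxy-4H-chromen-4-one F7. Iodination of F7 with N-iodosuccinimide in DMF at 0 °C should go ortho to the free 7-OH at C8, the less hindered position between O7 and O1, to give 9.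

**Further compounds**
F1 | step 8 | 1-[4,6-bis(benzyloxy)-2-hydroxy-3-iodophenyl]ethan-1-one | CC(=O)c1c(O)c(I)c(OCc2ccccc2)cc1OCc1ccccc1
F2 | step 8 | {[5-(benzyloxy)-2-[4-(benzyloxy)phenyl]-8-iodo-4-oxo-4H-chromen-7-yl]oxy}[2-acetyl-3,5-bis(benzyloxy)-6-iodophenoxy]di-tert-butylsilane | O=c1cc(-c2ccc(OCc3ccccc3)cc2)oc2c(I)c(O[Si](Oc3c(I)c(OCc4ccccc4)cc(OCc4ccccc4)c3C(C)=O)(C(C)(C)C)C(C)(C)C)cc(OCc3ccccc3)c12
F3 | step 12 | 8-{4,6-bis(benzyloxy)-3-[(2E)-3-[4-(benzyloxy)phenyl]prop-2-enoyl]-2-hydroxyphenyl}-5,7-bis(benzyloxy)-2-[4-(benzyloxy)phenyl]-4H-chromen-4-one | O=c1cc(-c2ccc(OCc3ccccc3)cc2)oc2c1c(OCc1ccccc1)cc(OCc1ccccc1)c2-c1c(OCc2ccccc2)cc(OCc2ccccc2)c(C(=O)/C=C/c2ccc(OCc3ccccc3)cc2)c1O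
F4 | step 12 | (2R) isomer of 18 | O=C1C[C@H](c2ccc(OCc3ccccc3)cc2)Oc2c1c(OCc1ccccc1)cc(OCc1ccccc1)c2-c1c(OCc2ccccc2)cc(OCc2ccccc2)c2c(=O)cc(-c3ccc(OCc4ccccc4)cc3)oc12
F5 | step 4 | (2E)-1-[2-(benzyloxy)-6-hydroxy-4-(methoxymethoxy)phenyl]-3-[4-(benzyloxy)phenyl]prop-2-en-1-one | O=C(/C=C/c1ccc(OCc2ccccc2)cc1)c1c(O)cc(OCOC)cc1OCc1ccccc1
F6 | step 4 | 5-(benzyloxy)-2-[4-(benzyloxy)phenyl]-7-(methoxymethoxy)-4H-chromen-4-one | O=c1cc(-c2ccc(OCc3ccccc3)cc2)oc2cc(OCOC)cc(OCc3ccccc3)c12
F7 | step 4 | 5-(benzyloxy)-2-[4-(benzyloxy)phenyl]-7-hydroxy-4H-chromen-4-one | O=c1cc(-c2ccc(OCc3ccccc3)cc2)oc2cc(O)cc(OCc3ccccc3)c12
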